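**Retrosynthetic overview**
1. The benzylic C–O bond, and with it the only stereocenter, is made last by catalyst-controlled Markovnikov hydration of an (E)-styrenyl tertiary alcohol.
2. The styrene comes from an aryl bromide and 2-methyl-3-buten-2-ol (Heck).
3. The free phenol of ring B comes from a formyl group (Baeyer–Villiger/Dakin), so the catechol needs no protecting group.
4. The diaryl ether C–O bond comes from an ortho-carboxylate-assisted Ullmann coupling of 3,6-dibromo-2-methoxybenzoic acid (ring A) with a hydroxymethyl-salicylaldehyde (ring B).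
5. No ring is built: ring A is 2,5-dibromoanisole (metalation/CO2), ring B is 2,6-bis(hydroxymethyl)-4-methylphenol; the rings are joined before the side chain is added.

Assumption: the stereocenter in the SMILES is (S); the sense of induction of the new hydration catalyst cannot be predicted, so the ligand is used as the enantiomer that delivers the (S)-alcohol.

**Step 1**
Reactants: 1 2,5-dibromoanisole (1,4-dibromo-2-methoxybenzene)
Product: 3 3,6-dibromo-2-methoxybenzoic acid, via 3,6-dibromo-2-methoxyphenyllithium 2 (not isolated)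
Conditions: LDA (1.1 equiv), THF, −78 °C, 1 h; CO2 (g), −78 °C to rt; 1 M HCl
Reagents that add atoms: carbon dioxide, O=C=O
Why: Directed ortho-metalation: the ring hydrogen flanked by OMe and Br is by far the most acidic, the aryllithium is stable at −78 °C, and carboxylation places CO2H between the methoxy group and the bromide that becomes the ether carbon; no stereocenter.

**Step 2**
Reactants: 4 2,6-bis(hydroxymethyl)-4-methylphenol
Product: 5 2-hydroxy-3-(hydroxymethyl)-5-methylbenzaldehyde
Conditions: activated MnO2 (about 4 equiv), CHCl3, rt, 18 h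
Reagents that add atoms: none
Why: Chemoselective MnO2 oxidation of a benzylic alcohol: the first formyl group, hydrogen-bonded to the phenol and electron-withdrawing, slows oxidation of the second CH2OH, so limited oxidant and time stop at the known mono-aldehyde; no stereocenter.

**Step 3**
Reactants: 3 3,6-dibromo-2-methoxybenzoic acid; 5 2-hydroxy-3-(hydroxymethyl)-5-methylbenzaldehyde (1.3 equiv)
Product: 6 3-bromo-6-[2-formyl-6-(hydroxymethyl)-4-methylphenoxy]-2-methoxybenzoic acid
Conditions: CuI (10 mol%), N,N-dimethylglycine (30 mol%), Cs2CO3 (3.5 equiv), DMF, 100 °C, argon; aq. citric acid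
Reagents that add atoms: none
Why: Ullmann diaryl ether synthesis with ortho-carboxylate assistance: the carboxylate of 3 binds monovalent copper and delivers it to the neighbouring C6–Br, so this bromide couples with the phenoxide of 5 while the C3–Br next to OMe and the benzylic alcohol stay untouched; no stereocenter.

**Step 4**
Reactants: 6 3-bromo-6-[2-formyl-6-(hydroxymethyl)-4-methylphenoxy]-2-methoxybenzoic acid
Product: 8 3-bromo-6-[2-hydroxy-6-(hydroxymethyl)-4-methylphenoxy]-2-methoxybenzoic acid, via aryl formate 7 (not isolated)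
Conditions: mCPBA (1.1 equiv), CH2Cl2, 0 °C to rt; then 1 M NaOH, MeOH, 0 °C, 15 min; HCl to pH 3
Reagents that add atoms: mCPBA (3-chloroperoxybenzoic acid), OOC(=O)c1cccc(Cl)c1
Why: Baeyer–Villiger oxidation used as a Dakin-type formyl-to-hydroxyl exchange: in the Criegee adduct the aryl group with the ortho aryloxy donor migrates to give formate 7, which dilute hydroxide cleaves to the phenol, and ring A has nothing the peracid attacks; no stereocenter.

**Step 5**
Reactants: 8 3-bromo-6-[2-hydroxy-6-(hydroxymethyl)-4-methylphenoxy]-2-methoxybenzoic acid; 9 2-methyl-3-buten-2-ol (3 equiv)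
Product: 10 6-[2-hydroxy-6-(hydroxymethyl)-4-methylphenoxy]-3-[(E)-3-hydroxy-3-methylbut-1-enyl]-2-methoxybenzoic acid
Conditions: Pd(OAc)2 (5 mol%), P(o-tol)3 (15 mol%), Et3N (5 equiv), DMF, 100 °C; aq. citric acid to pH 4
Reagents that add atoms: none
Why: Mizoroki–Heck reaction: zerovalent palladium inserts into the C3–Br bond, syn-insertion at the terminal alkene carbon and syn-β-hydride elimination give the linear (E)-styrene, and the tertiary carbinol cannot isomerise to a ketone; no stereocenter.

**Step 6**
Reactants: 10 6-[2-hydroxy-6-(hydroxymethyl)-4-methylphenoxy]-3-[(E)-3-hydroxy-3-methylbut-1-enyl]-2-methoxybenzoic acid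
Product: 11 3-[(1S)-1,3-dihydroxy-3-methylbutyl]-6-[2-hydroxy-6-(hydroxymethyl)-4-methylphenoxy]-2-methoxybenzoic acid
Conditions: chiral Co(salen*) (5 mol%; enantiomer chosen for the configuration of 11; divalent cobalt; salen* = dianion of trans-N,N'-bis(3,5-di-tert-butylsalicylidene)cyclohexane-1,2-diamine), N-fluoro-2,4,6-trimethylpyridinium tetrafluoroborate (2 equiv), PhSiH3 (1.2 equiv), H2O (30 equiv), acetone, −20 °C
Reagents that add atoms: water, O
Why: Proposed new method: catalyst-controlled enantioselective Markovnikov hydration of a β-substituted styrene, in which a cobalt hydride (made from the chiral Co(salen*) complex, the N-fluoropyridinium oxidant and the silane) transfers a hydrogen atom to the alkene carbon remote from the arene, the benzylic radical is captured and oxidised to a cationic alkyl–cobalt(salen*) species (tetravalent cobalt), and water displaces cobalt on the face left open by the ligand, which forms the benzylic C–O bond and sets the (S)-carbinol; the closest known reaction types are racemic Mukaiyama-type alkene hydration and cobalt–salen hydrogen-atom-transfer/radical–polar-crossover hydroalkoxylation, which to my knowledge is enantioselective only with intramolecular alcohol nucleophiles, so asymmetric intermolecular use of water on this substrate class is untested; the large excess of water is meant to outrun 4-exo closure by the tertiary hydroxyl.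

**Compound list**
1 | 2,5-dibromoanisole | COc1cc(Br)ccc1Br | starting material
2 | 3,6-dibromo-2-methoxyphenyllithium | COc1c([Li])c(Br)ccc1Br | intermediate
3 | 3,6-dibromo-2-methoxybenzoic acid | COc1c(Br)ccc(Br)c1C(=O)O | intermediate
4 | 2,6-bis(hydroxymethyl)-4-methylphenol | Cc1cc(CO)c(O)c(CO)c1 | starting material
5 | 2-hydroxy-3-(hydroxymethyl)-5-methylbenzaldehyde | Cc1cc(CO)c(O)c(C=O)c1 | intermediate
6 | 3-bromo-6-[2-formyl-6-(hydroxymethyl)-4-methylphenoxy]-2-methoxybenzoic acid | COc1c(Br)ccc(Oc2c(C=O)cc(C)cc2CO)c1C(=O)O | intermediate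
7 | 3-bromo-6-[2-(formyloxy)-6-(hydroxymethyl)-4-methylphenoxy]-2-methoxybenzoic acid | COc1c(Br)ccc(Oc2c(OC=O)cc(C)cc2CO)c1C(=O)O | intermediate
8 | 3-bromo-6-[2-hydroxy-6-(hydroxymethyl)-4-methylphenoxy]-2-methoxybenzoic acid | COc1c(Br)ccc(Oc2c(O)cc(C)cc2CO)c1C(=O)O | intermediate
9 | 2-methyl-3-buten-2-ol | C=CC(C)(C)O | starting material
10 | 6-[2-hydroxy-6-(hydroxymethyl)-4-methylphenoxy]-3-[(E)-3-hydroxy-3-methylbut-1-enyl]-2-methoxybenzoic acid | COc1c(/C=C/C(C)(C)O)ccc(Oc2c(O)cc(C)cc2CO)c1C(=O)O | intermediate
11 | 3-[(1S)-1,3-dihydroxy-3-methylbutyl]-6-[2-hydroxy-6-(hydroxymethyl)-4-methylphenoxy]-2-methoxybenzoic acid | COc1c([C@@H](O)CC(C)(C)O)ccc(Oc2c(O)cc(C)cc2CO)c1C(=O)O | target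

**Step count**
Total: 6 steps. Longest linear sequence: 5 steps (1, 3, 4, 5, 6).

**Steps most likely to fail**

Step 3 (Ullmann coupling). The ether is tri-ortho-substituted, the salicylaldehyde phenoxide is a weak, chelating nucleophile, and hydrodebromination or partial reaction at C3–Br can occur. The fallback sets out from 4 and comes back at 6, at the cost of two extra steps. Commercial 2-bromo-5-fluoroanisole F1 is lithiated between OMe and F (LDA, THF, −78 °C) to (3-bromo-6-fluoro-2-methoxyphenyl)lithium F2, which DMF converts to 3-bromo-6-fluoro-2-methoxybenzaldehyde F3. SNAr of F3 with the phenoxide of diol 4 (K2CO3, DMF, 80 °C) gives 3-bromo-6-[2,6-bis(hydroxymethyl)-4-methylphenoxy]-2-methoxybenzaldehyde F4; the fluoride ortho to a planar formyl group is a much better electrophile and the bromide is inert. Pinnick oxidation (NaClO2, NaH2PO4, 2-methyl-2-butene, t-BuOH/H2O) gives 3-bromo-6-[2,6-bis(hydroxymethyl)-4-methylphenoxy]-2-methoxybenzoic acid F5. MnO2 mono-oxidation of one of the two equivalent CH2OH groups then returns 6.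

Step 5 (Heck reaction). The bromide is electron-rich and flanked by OMe, the substrate carries three acidic groups, and product 10 is an acid-labile cinnamyl-type tertiary alcohol that sits next to its own carboxylic acid. The fallback sets out from 8 and comes back at 10. It is a Suzuki–Miyaura coupling of 8 with (E)-2-methyl-4-(4,4,5,5-tetramethyl-1,3,2-dioxaborolan-2-yl)but-3-en-2-ol F6 (PdCl2(dppf), K3PO4, dioxane/H2O, 80 °C). Transmetalation replaces carbopalladation/β-hydride elimination, the alkene geometry comes in with the reagent, and the lower temperature spares the allylic alcohol.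

Step 6 (new hydration). The 4-aryloxy-2-methoxybenzyl cation is well stabilised and may leave the chiral cobalt before water attacks, which would lower the ee. Oxetane closure by the tertiary hydroxyl and simple alkene reduction are further risks. The fallback uses known chemistry, sets out from 8 and comes back at 11.
- Heck reaction of 8 with methyl vinyl ketone (Pd(OAc)2, P(o-tol)3, Et3N, DMF, 90 °C) gives 6-[2-hydroxy-6-(hydroxymethyl)-4-methylphenoxy]-2-methoxy-3-[(E)-3-oxobut-1-enyl]benzoic acid F7.
- Copper-catalysed asymmetric conjugate borylation of its sodium salt (CuCl, the Josiphos antipode that gives the (S)-product, NaOtBu, B2pin2, MeOH, THF) gives 6-[2-hydroxy-6-(hydroxymethyl)-4-methylphenoxy]-2-methoxy-3-[(1S)-3-oxo-1-(4,4,5,5-tetramethyl-1,3,2-dioxaborolan-2-yl)butyl]benzoic acid F8.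
- F8 is oxidised in the same flask with NaBO3·4H2O, with retention, to 3-[(1S)-1-hydroxy-3-oxobutyl]-6-[2-hydroxy-6-(hydroxymethyl)-4-methylphenoxy]-2-methoxybenzoic acid F9.
- Excess MeMgBr with CeCl3 (THF, −78 °C) adds to the methyl ketone of F9 and gives 11.

**Further compounds**
F1 | step 3 | 2-bromo-5-fluoroanisole | COc1cc(F)ccc1Br
F2 | step 3 | (3-bromo-6-fluoro-2-methoxyphenyl)lithium | COc1c([Li])c(F)ccc1Br
F3 | step 3 | 3-bromo-6-fluoro-2-methoxybenzaldehyde | COc1c(Br)ccc(F)c1C=O
F4 | step 3 | 3-bromo-6-[2,6-bis(hydroxymethyl)-4-methylphenoxy]-2-methoxybenzaldehyde | COc1c(Br)ccc(Oc2c(CO)cc(C)cc2CO)c1C=O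
F5 | step 3 | 3-bromo-6-[2,6-bis(hydroxymethyl)-4-methylphenoxy]-2-methoxybenzoic acid | COc1c(Br)ccc(Oc2c(CO)cc(C)cc2CO)c1C(=O)O
F6 | step 5 | (E)-2-methyl-4-(4,4,5,5-tetramethyl-1,3,2-dioxaborolan-2-yl)but-3-en-2-ol | CC(C)(O)/C=C/B1OC(C)(C)C(C)(C)O1
F7 | step 6 | 6-[2-hydroxy-6-(hydroxymethyl)-4-methylphenoxy]-2-methoxy-3-[(E)-3-oxobut-1-enyl]benzoic acid | COc1c(/C=C/C(C)=O)ccc(Oc2c(O)cc(C)cc2CO)c1C(=O)O
F8 | step 6 | 6-[2-hydroxy-6-(hydroxymethyl)-4-methylphenoxy]-2-methoxy-3-[(1S)-3-oxo-1-(4,4,5,5-tetramethyl-1,3,2-dioxaborolan-2-yl)butyl]benzoic acid | COc1c([C@@H](B3OC(C)(C)C(C)(C)O3)CC(C)=O)ccc(Oc2c(O)cc(C)cc2CO)c1C(=O)O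
F9 | step 6 | 3-[(1S)-1-hydroxy-3-oxobutyl]-6-[2-hydroxy-6-(hydroxymethyl)-4-methylphenoxy]-2-methoxybenzoic acid | COc1c([C@@H](O)CC(C)=O)ccc(Oc2c(O)cc(C)cc2CO)c1C(=O)O
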